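**Retrosynthetic overview**

- The route rests on ring A of the flavonol: oxygen at C5 and at C8 stand para to each other, C7 carries methoxy and C6 carries hydrogen. This is the hydroquinone monoether that a chromium carbene, an alkoxyacetylene and one CO ligand assemble.
- Ring A is disconnected at C5–C6, C7–C8 and C8–C8a to a (4-oxo-4H-pyran-3-yl)(methoxy)carbene Cr(CO)5 complex and methoxyacetylene; the pyranone C2=C3 bond is the alkenyl unit, so rings B and C enter intact.
- The carbene carbon (future C5) is the carboxyl carbon of a pyranone-3-carbonyl chloride, acylated onto Na2Cr(CO)5 and O-methylated. A 3-metallated pyranone is avoided because it would open by β-elimination of the ring oxygen.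
- Ring C comes from C-acylation of the enaminone of tert-butyl 4-(benzyloxy)acetoacetate with the ring B aroyl chloride (from 3,5-dihydroxy-4-methoxybenzoic acid), then cyclocondensation.
- Ring order: B (bought), C (cyclocondensation), A (benzannulation); end game is 8-O-methylation and BCl3 cleavage of the 5-methyl ether and three benzyl ethers.

Key step: step 10

Remark: chromium carbonyl compounds are drawn with formal Cr=C bonds, the η6-arene complex 20 is written with its Cr(CO)3 unit dot-separated, and the enaminone double-bond geometry (8, 9) is left undefined because that carbon becomes a ring sp2 carbon.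

**Route**

Step 1
Reactants: 1 3,5-dihydroxy-4-methoxybenzoic acid
Product: 3 3,5-bis(benzyloxy)-4-methoxybenzoic acid, via benzyl ester 2 (not isolated)
Conditions: BnBr (3.5 equiv), K2CO3, DMF, 60 °C; then NaOH, H2O/MeOH/THF, 65 °C; HCl to pH 2
Reagents that add atoms: benzyl bromide (BrCc1ccccc1); sodium hydroxide ([Na+].[OH-])
Why: Williamson O-alkylation benzylates both phenols and the carboxylate, and saponification then cleaves only the benzyl ester because aryl benzyl ethers are inert to hydroxide.

Step 2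
Reactants: 3 3,5-bis(benzyloxy)-4-methoxybenzoic acid
Product: 4 3,5-bis(benzyloxy)-4-methoxybenzoyl chloride
Conditions: (COCl)2, cat. DMF, CH2Cl2, 0 °C to rt; evaporate, use crude
Reagents that add atoms: oxalyl chloride (ClC(=O)C(=O)Cl)
Why: Vilsmeier-type activation with oxalyl chloride and DMF is the standard acid chloride synthesis and leaves aryl benzyl and methyl ethers untouched.

Step 3
Reactants: 5 tert-butyl 4-chloro-3-oxobutanoate
Product: 6 tert-butyl 4-(benzyloxy)-3-oxobutanoate
Conditions: BnOH (1.05 equiv), NaH (2.2 equiv), THF, 0 °C to rt; cold 1 M HCl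
Reagents that add atoms: benzyl alcohol (OCc1ccccc1)
Why: Williamson ether synthesis in which sodium benzyloxide displaces the γ-chloride while the second equivalent of NaH holds the β-keto ester as its enolate, the standard preparation of 4-(benzyloxy)acetoacetates.

Step 4
Reactants: 6 tert-butyl 4-(benzyloxy)-3-oxobutanoate; 7 N,N-dimethylformamide dimethyl acetal
Product: 8 tert-butyl 4-(benzyloxy)-2-[(dimethylamino)methylidene]-3-oxobutanoate
Conditions: toluene, rt to 50 °C
Reagents that add atoms: none
Why: Aminomethylenation (Knoevenagel-type condensation with the amide acetal) occurs only at the doubly activated C2 methylene, C4 being far less acidic.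

Step 5
Reactants: 8 tert-butyl 4-(benzyloxy)-2-[(dimethylamino)methylidene]-3-oxobutanoate; 4 3,5-bis(benzyloxy)-4-methoxybenzoyl chloride
Product: 10 tert-butyl 5-(benzyloxy)-6-[3,5-bis(benzyloxy)-4-methoxyphenyl]-4-oxo-4H-pyran-3-carboxylate, via acylated enaminone 9 (not isolated)
Conditions: LiN(SiMe3)2 (2.2 equiv), THF, −78 °C; 4, −78 to −20 °C; then 1 M HCl, THF, rt
Reagents that add atoms: none
Why: Claisen-type C-acylation of the C4 lithium enolate (the only enolisable position) gives the 1,3-diketone, whose enol oxygen adds to the protonated aminomethylene carbon and expels dimethylamine (6-endo addition–elimination) to close the 4-pyranone, as in the known oxalate route to 3-alkoxy-4-pyranone carboxylates.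

Step 6
Reactants: 10 tert-butyl 5-(benzyloxy)-6-[3,5-bis(benzyloxy)-4-methoxyphenyl]-4-oxo-4H-pyran-3-carboxylate
Product: 11 5-(benzyloxy)-6-[3,5-bis(benzyloxy)-4-methoxyphenyl]-4-oxo-4H-pyran-3-carboxylic acid
Conditions: TFA/CH2Cl2 (1:3), 0 °C to rt
Reagents that add atoms: none
Why: Acidolysis of the tert-butyl ester (loss of 2-methylpropene) frees the acid without hydroxide, which would add to the unsubstituted C2 of the pyranone and open the ring, while benzyl ethers survive brief TFA treatment.

Step 7
Reactants: 11 5-(benzyloxy)-6-[3,5-bis(benzyloxy)-4-methoxyphenyl]-4-oxo-4H-pyran-3-carboxylic acid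
Product: 12 5-(benzyloxy)-6-[3,5-bis(benzyloxy)-4-methoxyphenyl]-4-oxo-4H-pyran-3-carbonyl chloride
Conditions: 1-chloro-N,N,2-trimethylprop-1-en-1-amine (1.2 equiv), CH2Cl2, 0 °C to rt; evaporate, use crude
Reagents that add atoms: 1-chloro-N,N,2-trimethylprop-1-en-1-amine (CC(C)=C(Cl)N(C)C)
Why: The α-chloroenamine (Ghosez reagent) forms the acid chloride under neutral conditions and so avoids the chloropyrylium formation that oxalyl chloride can cause at a 4-pyranone carbonyl.

Step 8
Reactants: 12 5-(benzyloxy)-6-[3,5-bis(benzyloxy)-4-methoxyphenyl]-4-oxo-4H-pyran-3-carbonyl chloride; 13 hexacarbonylchromium Cr(CO)6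
Product: 16 pentacarbonyl{methoxy[5-(benzyloxy)-6-(3,5-bis(benzyloxy)-4-methoxyphenyl)-4-oxo-4H-pyran-3-yl]methylidene}chromium, via Na2Cr(CO)5 14 (not isolated), via sodium acylchromate 15 (not isolated)
Conditions: Cr(CO)6, NaC10H8 (sodium naphthalenide, 2.05 equiv), THF, −78 to 0 °C; cannulate into 12, THF, −78 °C; evaporate; Me3OBF4 (1.05 equiv), CH2Cl2, 0 °C; chromatography under argon
Reagents that add atoms: trimethyloxonium tetrafluoroborate (C[O+](C)C.F[B-](F)(F)F)
Why: Semmelhack–Hegedus carbene synthesis, in which Na2Cr(CO)5 is acylated by the acid chloride at −78 °C (inverse addition keeps the dianion from meeting excess pyranone) and the acylchromate is O-methylated by the Meerwein salt, so that no 3-metallated pyranone is ever generated.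

Step 9
Reactants: 17 chloroacetaldehyde dimethyl acetal
Product: 19 methoxyacetylene, via sodium methoxyethynide 18 (not isolated)
Conditions: NaNH2 (3 equiv), liq. NH3, −33 °C; evaporate NH3; cold sat. aq. NH4Cl; distil into cold THF, use at once
Reagents that add atoms: none
Why: Twofold base-induced elimination (HCl, then methanol) with NaNH2 in liquid ammonia is the standard preparation of alkoxyacetylenes, and buffered protonation of the alkynide releases the volatile ynol ether.

Step 10
Reactants: 16 pentacarbonyl{methoxy[5-(benzyloxy)-6-(3,5-bis(benzyloxy)-4-methoxyphenyl)-4-oxo-4H-pyran-3-yl]methylidene}chromium; 19 methoxyacetylene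
Product: 21 3-(benzyloxy)-2-[3,5-bis(benzyloxy)-4-methoxyphenyl]-8-hydroxy-5,7-dimethoxy-4H-chromen-4-one, via arene Cr(CO)3 complex 20 (not isolated)
Conditions: 19 (2–3 equiv), THF (0.05 M), 50 °C, sealed tube, argon; then air, rt
Reagents that add atoms: none
Why: Proposed new method: loss of one CO from 16 (helped by transient chelation of the C4 carbonyl oxygen to chromium) lets methoxyacetylene insert into the Cr=C bond, CO insertion then gives a chromium-bound dienylketene, and 6π electrocyclisation onto the unsubstituted pyranone carbon C2 followed by enolisation gives the 4-methoxyphenol as its Cr(CO)3 complex 20, from which air releases 21; the carbene carbon becomes C5 with its methoxy group, the alkyne becomes C6–H and C7–OMe, and the CO ligand becomes C8–OH. The closest known reaction type is the Dötz benzannulation of alkenyl(alkoxy)carbene complexes of zerovalent chromium with terminal alkynes, which has not been run on a 4-pyranon-3-yl carbene or with this ynol ether. Ring A, the only ring closed, forms as a six-membered carbocycle by disrotatory 6π electrocyclic closure of the ketene carbon onto C2 of ring C, the pyranone C2=C3 bond serving as the alkenyl unit; no stereocentre is created. The step needs the alkyne to insert with its CH terminus bonded to the carbene carbon and its methoxy-bearing carbon next to the CO-derived carbon: the steric rule for terminal alkynes places the substituted carbon beside the new phenol carbon, and the ynol ether polarity (nucleophilic CH carbon, new carbene carbon stabilised by its own methoxy group) points the same way. It also needs CO insertion to outrun capture of the intermediate vinylcarbene by the neighbouring ketone oxygen, which a closed vessel and moderate temperature should favour.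

Step 11
Reactants: 21 3-(benzyloxy)-2-[3,5-bis(benzyloxy)-4-methoxyphenyl]-8-hydroxy-5,7-dimethoxy-4H-chromen-4-one
Product: 22 3-(benzyloxy)-2-[3,5-bis(benzyloxy)-4-methoxyphenyl]-5,7,8-trimethoxy-4H-chromen-4-one
Conditions: MeI, K2CO3, DMF, 40 °C
Reagents that add atoms: iodomethane (CI)
Why: Williamson methylation of the only free hydroxyl, a hindered but acidic phenol, should be clean because no other nucleophilic site is present.

Step 12
Reactants: 22 3-(benzyloxy)-2-[3,5-bis(benzyloxy)-4-methoxyphenyl]-5,7,8-trimethoxy-4H-chromen-4-one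
Product: 23 2-(3,5-dihydroxy-4-methoxyphenyl)-3,5-dihydroxy-7,8-dimethoxy-4H-chromen-4-one (CNP0165950.0)
Conditions: BCl3 (10 equiv), pentamethylbenzene (6 equiv), CH2Cl2, −78 to 0 °C; MeOH, then H2O
Reagents that add atoms: none
Why: Chelation-controlled Lewis acid demethylation, in which BCl3 bound between the C4 carbonyl and the peri 5-methoxy oxygen cleaves only that methyl ether, while the same reagent removes the three benzyl ethers at low temperature with pentamethylbenzene trapping the benzyl cations.

**Compound list**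

1 | 3,5-dihydroxy-4-methoxybenzoic acid | COc1c(O)cc(C(=O)O)cc1O | starting material
2 | benzyl 3,5-bis(benzyloxy)-4-methoxybenzoate | COc1c(OCc2ccccc2)cc(C(=O)OCc2ccccc2)cc1OCc1ccccc1 | intermediate
3 | 3,5-bis(benzyloxy)-4-methoxybenzoic acid | COc1c(OCc2ccccc2)cc(C(=O)O)cc1OCc1ccccc1 | intermediate
4 | 3,5-bis(benzyloxy)-4-methoxybenzoyl chloride | COc1c(OCc2ccccc2)cc(C(=O)Cl)cc1OCc1ccccc1 | intermediate
5 | tert-butyl 4-chloro-3-oxobutanoate | CC(C)(C)OC(=O)CC(=O)CCl | starting material
6 | tert-butyl 4-(benzyloxy)-3-oxobutanoate | CC(C)(C)OC(=O)CC(=O)COCc1ccccc1 | intermediate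
7 | N,N-dimethylformamide dimethyl acetal | COC(OC)N(C)C | starting material
8 | tert-butyl 4-(benzyloxy)-2-[(dimethylamino)methylidene]-3-oxobutanoate | CC(C)(C)OC(=O)C(=CN(C)C)C(=O)COCc1ccccc1 | intermediate
9 | tert-butyl 4-(benzyloxy)-5-[3,5-bis(benzyloxy)-4-methoxyphenyl]-2-[(dimethylamino)methylidene]-3,5-dioxopentanoate (present as its lithium enolate) | CC(C)(C)OC(=O)C(=CN(C)C)C(=O)C(OCc1ccccc1)C(=O)c1cc(OCc2ccccc2)c(OC)c(OCc2ccccc2)c1 | intermediate
10 | tert-butyl 5-(benzyloxy)-6-[3,5-bis(benzyloxy)-4-methoxyphenyl]-4-oxo-4H-pyran-3-carboxylate | CC(C)(C)OC(=O)C1=COC(c2cc(OCc3ccccc3)c(OC)c(OCc3ccccc3)c2)=C(OCc2ccccc2)C1=O | intermediate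
11 | 5-(benzyloxy)-6-[3,5-bis(benzyloxy)-4-methoxyphenyl]-4-oxo-4H-pyran-3-carboxylic acid | OC(=O)C1=COC(c2cc(OCc3ccccc3)c(OC)c(OCc3ccccc3)c2)=C(OCc2ccccc2)C1=O | intermediate
12 | 5-(benzyloxy)-6-[3,5-bis(benzyloxy)-4-methoxyphenyl]-4-oxo-4H-pyran-3-carbonyl chloride | ClC(=O)C1=COC(c2cc(OCc3ccccc3)c(OC)c(OCc3ccccc3)c2)=C(OCc2ccccc2)C1=O | intermediate
13 | hexacarbonylchromium Cr(CO)6 | O=C=[Cr](=C=O)(=C=O)(=C=O)(=C=O)=C=O | starting material
14 | disodium pentacarbonylchromate Na2Cr(CO)5 | [Na+].[Na+].O=C=[Cr-2](=C=O)(=C=O)(=C=O)=C=O | intermediate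
15 | sodium pentacarbonyl{[5-(benzyloxy)-6-(3,5-bis(benzyloxy)-4-methoxyphenyl)-4-oxo-4H-pyran-3-yl]carbonyl}chromate | [Na+].[O-]C(=[Cr](=C=O)(=C=O)(=C=O)(=C=O)=C=O)C1=COC(c2cc(OCc3ccccc3)c(OC)c(OCc3ccccc3)c2)=C(OCc2ccccc2)C1=O | intermediate
16 | pentacarbonyl{methoxy[5-(benzyloxy)-6-(3,5-bis(benzyloxy)-4-methoxyphenyl)-4-oxo-4H-pyran-3-yl]methylidene}chromium | COC(=[Cr](=C=O)(=C=O)(=C=O)(=C=O)=C=O)C1=COC(c2cc(OCc3ccccc3)c(OC)c(OCc3ccccc3)c2)=C(OCc2ccccc2)C1=O | intermediate
17 | chloroacetaldehyde dimethyl acetal | COC(CCl)OC | starting material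
18 | sodium methoxyethynide | [Na+].[C-]#COC | intermediate
19 | methoxyacetylene | COC#C | intermediate
20 | tricarbonyl(η6-arene)chromium complex of 21, metal on ring A | COc1cc(OC)c2c(=O)c(OCc3ccccc3)c(-c3cc(OCc4ccccc4)c(OC)c(OCc4ccccc4)c3)oc2c1O.O=C=[Cr](=C=O)=C=O | intermediate
21 | 3-(benzyloxy)-2-[3,5-bis(benzyloxy)-4-methoxyphenyl]-8-hydroxy-5,7-dimethoxy-4H-chromen-4-one | COc1cc(OC)c2c(=O)c(OCc3ccccc3)c(-c3cc(OCc4ccccc4)c(OC)c(OCc4ccccc4)c3)oc2c1O | intermediate
22 | 3-(benzyloxy)-2-[3,5-bis(benzyloxy)-4-methoxyphenyl]-5,7,8-trimethoxy-4H-chromen-4-one | COc1cc(OC)c2c(=O)c(OCc3ccccc3)c(-c3cc(OCc4ccccc4)c(OC)c(OCc4ccccc4)c3)oc2c1OC | intermediate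
23 | 2-(3,5-dihydroxy-4-methoxyphenyl)-3,5-dihydroxy-7,8-dimethoxy-4H-chromen-4-one | COc1cc(O)c2c(=O)c(O)c(-c3cc(O)c(OC)c(O)c3)oc2c1OC | target

**Step count**

Total steps: 12. Longest linear sequence: 9 steps (1, 2, 5, 6, 7, 8, 10, 11, 12 from compound 1; equally 3–8, 10–12 from compound 5).

**Steps most likely to fail, with fallbacks**

1. Step 10 (proposed new method). The reaction may stall at the methoxy-stabilised vinylcarbene after alkyne insertion, the neighbouring C4 ketone oxygen may capture that carbene before CO inserts, or the ynol ether may oligomerise on chromium.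
Fallback by known flavone chemistry, setting out from 4 and returning at 22: the acid chloride 4 would acylate the phenol of purchased 1-(2-hydroxy-3,4,6-trimethoxyphenyl)ethan-1-one (pyridine, DMAP) to give 2-acetyl-3,5,6-trimethoxyphenyl 3,5-bis(benzyloxy)-4-methoxybenzoate F1. Baker–Venkataraman rearrangement (KOH, pyridine, 50 °C) would give 1-[3,5-bis(benzyloxy)-4-methoxyphenyl]-3-(2-hydroxy-3,4,6-trimethoxyphenyl)propane-1,3-dione F2. Cyclodehydration (TsOH, toluene, 90 °C) would give 2-[3,5-bis(benzyloxy)-4-methoxyphenyl]-5,7,8-trimethoxy-4H-chromen-4-one F3. C3 lithiation with LiN(iPr)2 at −78 °C, borylation with B(OMe)3 and oxidation with H2O2/AcOH would give 2-[3,5-bis(benzyloxy)-4-methoxyphenyl]-3-hydroxy-5,7,8-trimethoxy-4H-chromen-4-one F4. Benzylation (BnBr, K2CO3, DMF) then gives 22.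

2. Step 8. The chromate dianion may transfer an electron to the pyranone or add in conjugate fashion at C2 instead of substituting the acyl chloride, or the Meerwein salt may alkylate the pyranone carbonyl.
Fallback by the Fischer route through an organomagnesium compound, setting out from 11 and returning at 16: ipso-iododecarboxylation of 11 (N-iodosuccinimide, K3PO4, MeCN, 60 °C) would give 3-(benzyloxy)-2-[3,5-bis(benzyloxy)-4-methoxyphenyl]-5-iodo-4H-pyran-4-one F5. Iodine–magnesium exchange (iPrMgCl·LiCl, THF, −40 °C) would give chloro{5-(benzyloxy)-6-[3,5-bis(benzyloxy)-4-methoxyphenyl]-4-oxo-4H-pyran-3-yl}magnesium F6; magnesium is chosen over lithium because the lithio compound would expel the ring oxygen by β-elimination. Addition to Cr(CO)6 (THF, 0 °C to rt) would give chloromagnesium pentacarbonyl{[5-(benzyloxy)-6-(3,5-bis(benzyloxy)-4-methoxyphenyl)-4-oxo-4H-pyran-3-yl]carbonyl}chromate F7, and O-methylation with Me3OBF4 gives 16.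

3. Step 5. The lithium enolate may be acylated on oxygen, or proton transfer from the acidic diketone may quench unreacted enolate, so that ring C is not assembled.
Fallback by aldol addition and oxidation, setting out from 4 and 8 and returning at 10: reduction of 4 with LiAlH(OtBu)3 (THF, −78 °C) would give 3,5-bis(benzyloxy)-4-methoxybenzaldehyde F8. Aldol addition of the lithium enolate of 8 (LiN(SiMe3)2, THF, −78 °C) to this aldehyde would give tert-butyl 4-(benzyloxy)-5-[3,5-bis(benzyloxy)-4-methoxyphenyl]-2-[(dimethylamino)methylidene]-5-hydroxy-3-oxopentanoate F9 as a diastereomer mixture whose stereocentres are lost in the next operation. Dess–Martin oxidation before any acid treatment gives 9, and 1 M HCl closes it to 10.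

**Further compounds**

F1 | step 10 | 2-acetyl-3,5,6-trimethoxyphenyl 3,5-bis(benzyloxy)-4-methoxybenzoate | CC(=O)c1c(OC)cc(OC)c(OC)c1OC(=O)c1cc(OCc2ccccc2)c(OC)c(OCc2ccccc2)c1
F2 | step 10 | 1-[3,5-bis(benzyloxy)-4-methoxyphenyl]-3-(2-hydroxy-3,4,6-trimethoxyphenyl)propane-1,3-dione | COc1cc(OC)c(C(=O)CC(=O)c2cc(OCc3ccccc3)c(OC)c(OCc3ccccc3)c2)c(O)c1OC
F3 | step 10 | 2-[3,5-bis(benzyloxy)-4-methoxyphenyl]-5,7,8-trimethoxy-4H-chromen-4-one | COc1cc(OC)c2c(=O)cc(-c3cc(OCc4ccccc4)c(OC)c(OCc4ccccc4)c3)oc2c1OC
F4 | step 10 | 2-[3,5-bis(benzyloxy)-4-methoxyphenyl]-3-hydroxy-5,7,8-trimethoxy-4H-chromen-4-one | COc1cc(OC)c2c(=O)c(O)c(-c3cc(OCc4ccccc4)c(OC)c(OCc4ccccc4)c3)oc2c1OC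
F5 | step 8 | 3-(benzyloxy)-2-[3,5-bis(benzyloxy)-4-methoxyphenyl]-5-iodo-4H-pyran-4-one | IC1=COC(c2cc(OCc3ccccc3)c(OC)c(OCc3ccccc3)c2)=C(OCc2ccccc2)C1=O
F6 | step 8 | chloro{5-(benzyloxy)-6-[3,5-bis(benzyloxy)-4-methoxyphenyl]-4-oxo-4H-pyran-3-yl}magnesium | Cl[Mg]C1=COC(c2cc(OCc3ccccc3)c(OC)c(OCc3ccccc3)c2)=C(OCc2ccccc2)C1=O
F7 | step 8 | chloromagnesium pentacarbonyl{[5-(benzyloxy)-6-(3,5-bis(benzyloxy)-4-methoxyphenyl)-4-oxo-4H-pyran-3-yl]carbonyl}chromate | Cl[Mg+].[O-]C(=[Cr](=C=O)(=C=O)(=C=O)(=C=O)=C=O)C1=COC(c2cc(OCc3ccccc3)c(OC)c(OCc3ccccc3)c2)=C(OCc2ccccc2)C1=O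
F8 | step 5 | 3,5-bis(benzyloxy)-4-methoxybenzaldehyde | COc1c(OCc2ccccc2)cc(C=O)cc1OCc1ccccc1
F9 | step 5 | tert-butyl 4-(benzyloxy)-5-[3,5-bis(benzyloxy)-4-methoxyphenyl]-2-[(dimethylamino)methylidene]-5-hydroxy-3-oxopentanoate (diastereomer mixture) | CC(C)(C)OC(=O)C(=CN(C)C)C(=O)C(OCc1ccccc1)C(O)c1cc(OCc2ccccc2)c(OC)c(OCc2ccccc2)c1
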